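Numbering: O1, C2, C3 and C3a–C7a of the 2,3-dihydrobenzofuran, and C1′ for the carbinol carbon on C5. The target is the trans-(2S,3R) ring with a (1′R) side chain.
Retrosynthetic cuts, in order: the aldehyde C=O (back to the CH3 of an isopropenyl group), the tigloyl–O and acetyl–O bonds, then O1–C2 and C2–C3 together, and last the C3–C3a (formyl) bond and the C1′–H bond of an aryl methyl ketone.
Enabling feature: in the five-membered ring a single carbon, C2, separates the ring oxygen O1 from the oxygen-bearing benzylic carbon C3, and it carries the 2-propenyl unit. C2 can therefore arrive as the carbanionic carbon of a methallyl sulfonium ylide, while a salicylaldehyde brings the benzene ring, O1 and C3.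
Forward order: the benzene ring is bought, then the side-chain carbinol, the formyl group and a phenol mask are installed. The ylide builds an oxirane on C2–C3, and release of the phenoxide in the same flask turns it into the dihydrofuran ring (O1–C2). Acetate, tiglate and enal follow.
Stereochemistry: C1′ comes from asymmetric transfer hydrogenation. C3 and C2 come from twofold-symmetric (2S,5S)-2,5-dimethylthiolane via the trans-(2R,3R) epoxide, whose SN2 opening keeps C3 (R) and inverts C2 (to S), giving the trans ring.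
Design points: the phenol stays silylated until the epoxide exists, so that only the double-inversion path is open. The sulfide enantiomer is the one made from (2R,5R)-hexane-2,5-diol.

Key step: step 10

Assumption: the methallyl ylide of 2,5-dimethylthiolane is taken to follow the sense of induction established for this sulfide with aromatic aldehydes, (2R,5R) sulfide to (S,S) trans epoxide, so the (2S,5S) sulfide is used for the (R,R) epoxide; both enantiomers of the diol precursor are commercial.

Step 1
Reactants: 1 p-hydroxyacetophenone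
Product: 2 p-(tert-butyldimethylsilyloxy)acetophenone (TBS = tert-butyldimethylsilyl)
Conditions: TBSCl, imidazole, DMF, rt
Reagents that add atoms: tert-butyldimethylsilyl chloride (TBSCl), CC(C)(C)[Si](C)(C)Cl
Why: Imidazole-promoted silylation of a phenol removes the acidic OH, which would slow hydride transfer to an already electron-rich ketone and would leave a racemisation-prone 4-hydroxybenzylic alcohol after reduction.

Step 2
Reactants: 2 p-(tert-butyldimethylsilyloxy)acetophenone
Product: 3 (1R)-1-[4-(tert-butyldimethylsilyloxy)phenyl]ethanol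
Conditions: RuCl[(R,R)-TsDPEN](p-cymene) (1 mol %), HCO2H/Et3N 5:2, 30 °C
Reagents that add atoms: none
Why: Noyori–Ikariya asymmetric transfer hydrogenation of an aryl methyl ketone, in which the ruthenium hydride of the (R,R)-diamine ligand delivers hydrogen to the Si face through the six-membered, CH/π-organised transition state and so sets C1′ as R.

Step 3
Reactants: 3 (1R)-1-[4-(tert-butyldimethylsilyloxy)phenyl]ethanol
Product: 4 tert-butyl{4-[(1R)-1-(tert-butyldimethylsilyloxy)ethyl]phenoxy}dimethylsilane
Conditions: TBSCl, imidazole, DMF, rt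
Reagents that add atoms: tert-butyldimethylsilyl chloride (TBSCl), CC(C)(C)[Si](C)(C)Cl
Why: Routine imidazole-promoted silylation of a secondary alcohol leaves the C1′–O bond and hence the R configuration untouched and installs an oxygen substituent that is a poor nucleofuge para to the later phenoxide.

Step 4
Reactants: 4 tert-butyl{4-[(1R)-1-(tert-butyldimethylsilyloxy)ethyl]phenoxy}dimethylsilane
Product: 5 p-[(1R)-1-(tert-butyldimethylsilyloxy)ethyl]phenol
Conditions: Cs2CO3 (0.5 equiv), DMF/H2O 10:1, rt
Reagents that add atoms: none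
Why: Chemoselective carbonate-mediated hydrolysis of an aryl silyl ether works because phenoxide leaves silicon far more readily than a secondary alkoxide, so the alkyl TBS ether should stay.

Step 5
Reactants: 5 p-[(1R)-1-(tert-butyldimethylsilyloxy)ethyl]phenol
Product: 6 salicylaldehyde 2-hydroxy-5-[(1R)-1-(tert-butyldimethylsilyloxy)ethyl]benzaldehyde
Conditions: MgCl2, Et3N, (CH2O)n, THF, reflux
Reagents that add atoms: paraformaldehyde (source of formaldehyde), C=O
Why: Casnati–Skattebøl ortho-formylation, in which the magnesium phenoxide directs formaldehyde to the ortho carbon and a second formaldehyde oxidises the benzylic alkoxide by hydride transfer, can give only one regioisomer because the para position is blocked and the two ortho positions are equivalent.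

Step 6
Reactants: 6 salicylaldehyde 2-hydroxy-5-[(1R)-1-(tert-butyldimethylsilyloxy)ethyl]benzaldehyde
Product: 7 O-silyl salicylaldehyde 2-(tert-butyldimethylsilyloxy)-5-[(1R)-1-(tert-butyldimethylsilyloxy)ethyl]benzaldehyde
Conditions: TBSCl, imidazole, CH2Cl2, 0 °C → rt
Reagents that add atoms: tert-butyldimethylsilyl chloride (TBSCl), CC(C)(C)[Si](C)(C)Cl
Why: Imidazole-promoted silylation of the salicylaldehyde OH restores the full electrophilicity of the formyl group and keeps the phenoxide out of the C–C bond-forming event of step 10.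

Step 7
Reactants: 8 (2R,5R)-hexane-2,5-diol
Product: 9 (2R,5R)-hexane-2,5-diyl dimethanesulfonate
Conditions: MsCl, Et3N, CH2Cl2, 0 °C
Reagents that add atoms: methanesulfonyl chloride, CS(=O)(=O)Cl
Why: Standard mesylation breaks only O–H bonds, so both carbinol carbons keep the R configuration.

Step 8
Reactants: 9 (2R,5R)-hexane-2,5-diyl dimethanesulfonate
Product: 10 (2S,5S)-2,5-dimethylthiolane
Conditions: Na2S·9H2O, EtOH, rt
Reagents that add atoms: sodium sulfide nonahydrate (Na2S·9H2O), [Na+].[Na+].[S-2]
Why: Double SN2 displacement by sulfide (intermolecular, then 5-exo-tet), each with inversion, turns the (2R,5R) dimesylate into the trans-(2S,5S) thiolane.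

Step 9
Reactants: 10 (2S,5S)-2,5-dimethylthiolane; 11 methallyl bromide (3-bromo-2-methylprop-1-ene)
Product: 12 (2S,5S)-2,5-dimethyl-1-(2-methylallyl)thiolan-1-ium tetrafluoroborate
Conditions: AgBF4, CH2Cl2, 0 °C → rt, dark
Reagents that add atoms: AgBF4, [Ag+].F[B-](F)(F)F
Why: S-Alkylation of a dialkyl sulfide by an allylic bromide is driven by precipitation of AgBr, and only one sulfonium salt can form because the two lone pairs of the twofold-symmetric sulfide are equivalent.

Step 10
Reactants: 7 O-silyl salicylaldehyde 2-(tert-butyldimethylsilyloxy)-5-[(1R)-1-(tert-butyldimethylsilyloxy)ethyl]benzaldehyde; 12 (2S,5S)-2,5-dimethyl-1-(2-methylallyl)thiolan-1-ium tetrafluoroborate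
Product: 17 (2S,3R)-5-[(1R)-1-(tert-butyldimethylsilyloxy)ethyl]-2-(prop-1-en-2-yl)-2,3-dihydro-1-benzofuran-3-ol, via ylide 13 (not isolated), via anti betaine 14 (not isolated), via trans vinyl epoxide 15 (not isolated), via epoxy phenoxide 16 (not isolated)
Conditions: 12 (1.2 equiv), KN(SiMe3)2 (1.15 equiv), THF, −78 °C; add 7, −78 → −40 °C; then Bu4NF (1.0 equiv, THF), −78 → 0 °C; H2O
Reagents that add atoms: none
Why: KN(SiMe3)2 removes a methallylic proton of 12, ylide 13 adds to the formyl carbon of 7 (C2–C3 bond), and the anti betaine 14 closes by 3-exo-tet displacement of sulfide 10 to the trans epoxide 15 while the syn betaine largely reverts, which is the known asymmetric sulfonium ylide epoxidation of aromatic aldehydes to trans vinyl epoxides. Both epoxide carbons are set by the twofold-symmetric sulfide, in which one ring methyl group fixes the ylide conformation and the other blocks one ylide face, so that the (2S,5S) sulfide should lead to the (2R,3R) epoxide, and the remote C1′ centre plays no part. One equivalent of Bu4NF then cleaves the aryl silyl ether far faster than the secondary alkyl one, and phenoxide 16 attacks the allylic epoxide carbon from the rear (O1–C2 bond) in a 5-endo opening of the oxirane, the known cyclisation of 2-(oxiranyl)phenols to trans-2,3-dihydrobenzofuran-3-ols. C3 stays R because its C–O bond is never broken, C2 is inverted from R to S, and a trans epoxide opened with inversion maps onto the trans ring. The phenol is kept silylated during C–C bond formation because a free ortho phenoxide would deactivate the aldehyde and could expel the sulfide directly from a betaine (5-exo-tet, a single inversion), which gives the cis ring from 14 and the mirror-image trans ring from the syn betaine, and a silyl mask is chosen because an acyl one would migrate to the betaine alkoxide. The step needs SN2 opening at C2 rather than SN2′, SN1 or ortho-quinone-methide opening at C3, and this is secured by the allylic π system on C2, by the four-membered ring that attack at C3 would require, and by the aprotic, Lewis acid free medium at low temperature.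

Step 11
Reactants: 17 (2S,3R)-5-[(1R)-1-(tert-butyldimethylsilyloxy)ethyl]-2-(prop-1-en-2-yl)-2,3-dihydro-1-benzofuran-3-ol
Product: 18 (2S,3R)-5-[(1R)-1-(tert-butyldimethylsilyloxy)ethyl]-2-(prop-1-en-2-yl)-2,3-dihydro-1-benzofuran-3-yl acetate
Conditions: Ac2O, pyridine, 4-(dimethylamino)pyridine (cat.), CH2Cl2, 0 °C
Reagents that add atoms: acetic anhydride, CC(=O)OC(C)=O
Why: Nucleophile-catalysed acetylation of a secondary alcohol under basic conditions leaves the C3–O bond intact (R retained) and avoids the acid that would ionise C3 and aromatise the ring to a benzofuran.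

Step 12
Reactants: 18 (2S,3R)-5-[(1R)-1-(tert-butyldimethylsilyloxy)ethyl]-2-(prop-1-en-2-yl)-2,3-dihydro-1-benzofuran-3-yl acetate
Product: 19 (2S,3R)-5-[(1R)-1-hydroxyethyl]-2-(prop-1-en-2-yl)-2,3-dihydro-1-benzofuran-3-yl acetate
Conditions: Bu4NF/AcOH 1:1, THF, rt
Reagents that add atoms: none
Why: Fluoride-mediated desilylation buffered with acetic acid keeps the medium too weakly basic to cleave or eliminate the C3 acetate (whose C2–H is syn to it in the trans ring) and too weakly acidic to ionise the 4-alkoxybenzylic carbinol.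

Step 13
Reactants: 19 (2S,3R)-5-[(1R)-1-hydroxyethyl]-2-(prop-1-en-2-yl)-2,3-dihydro-1-benzofuran-3-yl acetate; 20 tiglic acid [(2E)-2-methylbut-2-enoic acid]
Product: 21 (1R)-1-[(2S,3R)-3-acetoxy-2-(prop-1-en-2-yl)-2,3-dihydro-1-benzofuran-5-yl]ethyl (2E)-2-methylbut-2-enoate
Conditions: N,N′-dicyclohexylcarbodiimide (DCC), 4-(dimethylamino)pyridine (cat.), CH2Cl2, 0 °C → rt
Reagents that add atoms: none
Why: Steglich esterification acylates at oxygen and so retains the R configuration of C1′, and the E geometry of the tiglate is the thermodynamically preferred one and is not at risk.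

Step 14
Reactants: 21 (1R)-1-[(2S,3R)-3-acetoxy-2-(prop-1-en-2-yl)-2,3-dihydro-1-benzofuran-5-yl]ethyl (2E)-2-methylbut-2-enoate
Product: 23 (1R)-1-[(2S,3R)-3-acetoxy-2-(3-oxoprop-1-en-2-yl)-2,3-dihydro-1-benzofuran-5-yl]ethyl (2E)-2-methylbut-2-enoate (CNP0294391.1), via allylic alcohol 22 (not isolated)
Conditions: SeO2 (0.3 equiv), t-BuOOH (decane), CH2Cl2, 0 °C → rt; crude, then MnO2, CH2Cl2, rt
Reagents that add atoms: selenium dioxide, O=[Se]=O; tert-butyl hydroperoxide, CC(C)(C)OO
Why: Selenium dioxide allylic oxidation (ene reaction, then [2,3]-sigmatropic shift, with t-BuOOH as terminal oxidant) should take the methyl group of the electron-richer 1,1-disubstituted alkene rather than the ester-deactivated tiglate alkene or the tertiary C2–H, and MnO2 oxidation of the crude allylic alcohol/enal mixture converges on the enal, as is known for isopropenyl groups.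

Compound list
1 | p-hydroxyacetophenone (4-hydroxyacetophenone) | CC(=O)c1ccc(O)cc1 | starting material
2 | p-(tert-butyldimethylsilyloxy)acetophenone | CC(=O)c1ccc(O[Si](C)(C)C(C)(C)C)cc1 | intermediate
3 | (1R)-1-[4-(tert-butyldimethylsilyloxy)phenyl]ethanol | C[C@@H](O)c1ccc(O[Si](C)(C)C(C)(C)C)cc1 | intermediate
4 | tert-butyl{4-[(1R)-1-(tert-butyldimethylsilyloxy)ethyl]phenoxy}dimethylsilane | C[C@@H](O[Si](C)(C)C(C)(C)C)c1ccc(O[Si](C)(C)C(C)(C)C)cc1 | intermediate
5 | 4-[(1R)-1-(tert-butyldimethylsilyloxy)ethyl]phenol | C[C@@H](O[Si](C)(C)C(C)(C)C)c1ccc(O)cc1 | intermediate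
6 | 2-hydroxy-5-[(1R)-1-(tert-butyldimethylsilyloxy)ethyl]benzaldehyde | O=Cc1cc([C@@H](C)O[Si](C)(C)C(C)(C)C)ccc1O | intermediate
7 | 2-(tert-butyldimethylsilyloxy)-5-[(1R)-1-(tert-butyldimethylsilyloxy)ethyl]benzaldehyde | O=Cc1cc([C@@H](C)O[Si](C)(C)C(C)(C)C)ccc1O[Si](C)(C)C(C)(C)C | intermediate
8 | (2R,5R)-hexane-2,5-diol | C[C@@H](O)CC[C@@H](C)O | starting material
9 | (2R,5R)-hexane-2,5-diyl dimethanesulfonate | C[C@@H](OS(C)(=O)=O)CC[C@@H](C)OS(C)(=O)=O | intermediate
10 | (2S,5S)-2,5-dimethylthiolane | C[C@H]1CC[C@H](C)S1 | intermediate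
11 | methallyl bromide (3-bromo-2-methylprop-1-ene) | C=C(C)CBr | starting material
12 | (2S,5S)-2,5-dimethyl-1-(2-methylallyl)thiolan-1-ium tetrafluoroborate | C=C(C)C[S+]1[C@@H](C)CC[C@@H]1C.F[B-](F)(F)F | intermediate
13 | (2S,5S)-2,5-dimethylthiolan-1-ium 2-methylallylide (ylide) | C=C(C)[CH-][S+]1[C@@H](C)CC[C@@H]1C | intermediate
14 | anti betaine, (1R,2S)-1-{2-(TBSO)-5-[(1R)-1-(TBSO)ethyl]phenyl}-2-[(2S,5S)-2,5-dimethylthiolan-1-ium-1-yl]-3-methylbut-3-en-1-olate | C=C(C)[C@H]([S+]1[C@@H](C)CC[C@@H]1C)[C@H]([O-])c2cc([C@@H](C)O[Si](C)(C)C(C)(C)C)ccc2O[Si](C)(C)C(C)(C)C | intermediate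
15 | (2R,3R)-2-{2-(TBSO)-5-[(1R)-1-(TBSO)ethyl]phenyl}-3-(prop-1-en-2-yl)oxirane (trans) | C=C(C)[C@H]1O[C@@H]1c2cc([C@@H](C)O[Si](C)(C)C(C)(C)C)ccc2O[Si](C)(C)C(C)(C)C | intermediate
16 | tetrabutylammonium 4-[(1R)-1-(TBSO)ethyl]-2-[(2R,3R)-3-(prop-1-en-2-yl)oxiran-2-yl]phenolate | C=C(C)[C@H]1O[C@@H]1c2cc([C@@H](C)O[Si](C)(C)C(C)(C)C)ccc2[O-].CCCC[N+](CCCC)(CCCC)CCCC | intermediate
17 | (2S,3R)-5-[(1R)-1-(tert-butyldimethylsilyloxy)ethyl]-2-(prop-1-en-2-yl)-2,3-dihydro-1-benzofuran-3-ol | C=C(C)[C@@H]1Oc2ccc([C@@H](C)O[Si](C)(C)C(C)(C)C)cc2[C@H]1O | intermediate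
18 | (2S,3R)-5-[(1R)-1-(tert-butyldimethylsilyloxy)ethyl]-2-(prop-1-en-2-yl)-2,3-dihydro-1-benzofuran-3-yl acetate | C=C(C)[C@@H]1Oc2ccc([C@@H](C)O[Si](C)(C)C(C)(C)C)cc2[C@H]1OC(C)=O | intermediate
19 | (2S,3R)-5-[(1R)-1-hydroxyethyl]-2-(prop-1-en-2-yl)-2,3-dihydro-1-benzofuran-3-yl acetate | C=C(C)[C@@H]1Oc2ccc([C@@H](C)O)cc2[C@H]1OC(C)=O | intermediate
20 | tiglic acid, (2E)-2-methylbut-2-enoic acid | C/C=C(\C)C(=O)O | starting material
21 | (1R)-1-[(2S,3R)-3-acetoxy-2-(prop-1-en-2-yl)-2,3-dihydro-1-benzofuran-5-yl]ethyl (2E)-2-methylbut-2-enoate | C=C(C)[C@@H]1Oc2ccc([C@@H](C)OC(=O)/C(C)=C/C)cc2[C@H]1OC(C)=O | intermediate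
22 | (1R)-1-[(2S,3R)-3-acetoxy-2-(3-hydroxyprop-1-en-2-yl)-2,3-dihydro-1-benzofuran-5-yl]ethyl (2E)-2-methylbut-2-enoate | C=C(CO)[C@@H]1Oc2ccc([C@@H](C)OC(=O)/C(C)=C/C)cc2[C@H]1OC(C)=O | intermediate
23 | (1R)-1-[(2S,3R)-3-acetoxy-2-(3-oxoprop-1-en-2-yl)-2,3-dihydro-1-benzofuran-5-yl]ethyl (2E)-2-methylbut-2-enoate (CNP0294391.1) | C=C(C=O)[C@@H]1Oc2ccc([C@@H](C)OC(=O)/C(C)=C/C)cc2[C@H]1OC(C)=O | target

Total step count: 14. Longest linear sequence: 11 steps (steps 1–6 and 10–14); the sulfonium salt takes 3 steps (7–9) in a parallel branch.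

Steps most likely to fail

Step 10.
- Possible failure: facial or trans selectivity may be incomplete when the ylide adds to an ortho-substituted, electron-rich aldehyde. The aryl silyl group may transfer to the betaine alkoxide and free the phenoxide too early. The geometrically strained 5-endo opening may be slow and give way to opening at C3 through an ortho-quinone methide.
- Fallback: C2–C3 is made as an alkene and the oxirane oxygen is added afterwards under reagent control. Setting out from 7, Horner–Wadsworth–Emmons olefination with lithiated diethyl (2-methylallyl)phosphonate (n-BuLi, THF, −78 °C to rt) should give the (E)-diene 2-(TBSO)-5-[(1R)-1-(TBSO)ethyl]-1-[(1E)-3-methylbuta-1,3-dien-1-yl]benzene F1.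
- Shi epoxidation (1,2:4,5-di-O-isopropylidene-β-D-erythro-2,3-hexodiulo-2,6-pyranose, KHSO5, K2CO3 buffer, MeCN/dimethoxymethane/H2O, 0 °C) should take the trans-disubstituted styrenyl alkene in preference to the 1,1-disubstituted one. With the D-fructose-derived ketone it should give the (R,R) epoxide.
- Return: the fallback comes back to the route at 15, now isolated, which Bu4NF carries on to 17 as in the second half of step 10.

Step 14.
- Possible failure: the ene step may lose site selectivity (allylic methyl groups of the tiglate, C2–H). The acidic selenium medium may solvolyse the ionisable 4-alkoxybenzylic tiglate, with loss of the C1′ configuration.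
- Fallback: the order of events is changed so that the oxidation meets a substrate with a single alkene and no ionisable ester. Setting out from 18, SeO2/t-BuOOH (CH2Cl2, rt) should give the allylic alcohol (2S,3R)-5-[(1R)-1-(TBSO)ethyl]-2-(3-hydroxyprop-1-en-2-yl)-2,3-dihydro-1-benzofuran-3-yl acetate F2.
- MnO2 should then give the enal (2S,3R)-5-[(1R)-1-(TBSO)ethyl]-2-(3-oxoprop-1-en-2-yl)-2,3-dihydro-1-benzofuran-3-yl acetate F3. Bu4NF/AcOH should give the hydroxy enal (2S,3R)-5-[(1R)-1-hydroxyethyl]-2-(3-oxoprop-1-en-2-yl)-2,3-dihydro-1-benzofuran-3-yl acetate F4.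
- Return: Steglich esterification of the hydroxy enal with 20 comes back to the route at 23.

Step 5.
- Possible failure: at reflux the magnesium phenoxide may expel the para benzylic silyloxy group through a para-quinone methide. This would racemise C1′ or lose the side-chain oxygen by tautomerisation to the styrene.
- Fallback: the formyl carbon is introduced at low temperature on the silylated phenol by halogen–metal exchange instead of phenoxide-directed formylation. Setting out from 5, N-iodosuccinimide (MeCN, 0 °C) should give 2-iodo-4-[(1R)-1-(TBSO)ethyl]phenol F5. TBSCl/imidazole should give its silyl ether tert-butyl{2-iodo-4-[(1R)-1-(TBSO)ethyl]phenoxy}dimethylsilane F6.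
- Iodine–magnesium exchange (i-PrMgCl·LiCl, THF, −20 °C) should give {2-(TBSO)-5-[(1R)-1-(TBSO)ethyl]phenyl}magnesium chloride F7, which is quenched with DMF (aq NH4Cl work-up).
- Return: the fallback comes back to the route at 7 and bypasses 6.

Further compounds
F1 | step 10 | 2-(TBSO)-5-[(1R)-1-(TBSO)ethyl]-1-[(1E)-3-methylbuta-1,3-dien-1-yl]benzene | C=C(C)/C=C/c1cc([C@@H](C)O[Si](C)(C)C(C)(C)C)ccc1O[Si](C)(C)C(C)(C)C
F2 | step 14 | (2S,3R)-5-[(1R)-1-(TBSO)ethyl]-2-(3-hydroxyprop-1-en-2-yl)-2,3-dihydro-1-benzofuran-3-yl acetate | C=C(CO)[C@@H]1Oc2ccc([C@@H](C)O[Si](C)(C)C(C)(C)C)cc2[C@H]1OC(C)=O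
F3 | step 14 | (2S,3R)-5-[(1R)-1-(TBSO)ethyl]-2-(3-oxoprop-1-en-2-yl)-2,3-dihydro-1-benzofuran-3-yl acetate | C=C(C=O)[C@@H]1Oc2ccc([C@@H](C)O[Si](C)(C)C(C)(C)C)cc2[C@H]1OC(C)=O
F4 | step 14 | (2S,3R)-5-[(1R)-1-hydroxyethyl]-2-(3-oxoprop-1-en-2-yl)-2,3-dihydro-1-benzofuran-3-yl acetate | C=C(C=O)[C@@H]1Oc2ccc([C@@H](C)O)cc2[C@H]1OC(C)=O
F5 | step 5 | 2-iodo-4-[(1R)-1-(TBSO)ethyl]phenol | C[C@@H](O[Si](C)(C)C(C)(C)C)c1ccc(O)c(I)c1
F6 | step 5 | tert-butyl{2-iodo-4-[(1R)-1-(TBSO)ethyl]phenoxy}dimethylsilane | C[C@@H](O[Si](C)(C)C(C)(C)C)c1ccc(O[Si](C)(C)C(C)(C)C)c(I)c1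
F7 | step 5 | {2-(TBSO)-5-[(1R)-1-(TBSO)ethyl]phenyl}magnesium chloride | C[C@@H](O[Si](C)(C)C(C)(C)C)c1ccc(O[Si](C)(C)C(C)(C)C)c([Mg]Cl)c1
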